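You cannot hurry the substrate in these runs with more coupling partner.

| setting | noon | winter | spring | dusk | blue | amber | teal |
|---|---|---|---|---|---|---|---|
| substrate | 0.084 M | 0.084 M | 0.084 M | 0.13 M | 0.084 M | 0.084 M (fed, over 12 h) | 0.084 M |
| coupling partner | 2.5 equiv | 1.2 equiv | 1.9 equiv | 2.5 equiv | 2.50 equiv | 2.50 equiv | 2.50 equiv (fed, over 12 h) |
| capture agent | 8.4 mM | 8.4 mM | 8.4 mM | 8.4 mM | 8.40 mM | 8.40 mM | 8.40 mM |
| remark | run made earlier | run made earlier | run made earlier | run made earlier | everything together at the start | all else is in the flask from the start; the feed brings no volume worth counting | all else is in the flask from the start; the feed brings no volume worth counting |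
| time |  |  |  |  | 15 h | 15 h | 15 h |

- noon (time / h: target / %, substrate / %): 1.33: 14.8, 38.5; 2.50: 30.9, 21.9; 4.00: 44.7, 13.5; 5.00: 51.4, 9.9; 6.00: 56.9, 7.3; 8.00: 59.2, 3.1; 10.0: 62.5, 1.9
- winter (time / h: target / %, substrate / %): 1.00: 9.6, 46.4; 1.33: 15.5, 39.1; 2.00: 24.4, 30.2; 3.00: 38.0, 20.3; 5.00: 54.5, 9.6; 8.00: 63.4, 2.1; 12.0: 66.8, 0.8
- spring (time / h: target / %, substrate / %): 0.667: 4.6, 50.7; 2.00: 24.2, 28.9; 3.00: 36.4, 20.0; 5.00: 53.5, 9.3; 8.00: 61.2, 2.5; 10.0: 64.6, 2.3; 12.0: 69.4, 2.5
- dusk (time / h: target / %, substrate / %): 1.00: 9.3, 41.7; 2.00: 21.1, 25.8; 3.00: 34.5, 20.5; 6.00: 52.8, 6.7; 12.0: 65.4, 1.5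

(scatter of a reading: 1 percentage point)

* the flask with the highest amount of target, in percent of the substrate charged ("all alike" if they lie within 1.5 percentage points) (blue / amber / teal / all alike)
* final target, as a percentage of the substrate charged, in blue
* final target, as a percentage of the substrate charged, in amber
* final target, as a percentage of the substrate charged, in teal

- the numbers in the tables scatter by 1 percentage point (one standard deviation)

1. Take noon, whose charges are blue's, and treat its substrate tail as exponential. The drain time, the time in which unfinished material falls by a factor e, is then 2.81 h. Noon has twice winter's partner, yet it drains more slowly than winter's 2.25 h. Dusk, at higher [substrate], gives 2.97 h. So I read the loss as first order in [substrate] and zero order in [coupling partner].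

2. Run noon's tail back to time zero and it meets 53.3 %, about half of the charge. That is the knee: the rest leaves substrate before the first reading, into something unread. Target starts low, then passes substrate by 2.50 h.

3. The last readings of winter, spring and dusk, all at 12.0 h, average 67.2 %. So I put blue there.

4. In amber, a steady feed leaves 23.4 % of the charge unfinished when it stops, and 8.07 % at the asked time. That gives me 61.8 %.

5. Teal's feed delivers winter's partner after 5.76 h, twice the drain time. At 8.00 h, target falls from winter through spring to noon by 4.2 percentage points. So I put teal first, at 71.4 %.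

The forecast says blue, with 68 %, 62 % and 66 %, "assuming the zero order in partner persists at low partner levels". We part on teal.

    substrate ⇌ intermediate A (K = 0.578, k = 0.0452 /min)
    substrate + coupling partner ⇌ intermediate B (K = 1.70 /M, k = 0.0110 /M/min)
    intermediate A → intermediate C (k = 0.0190 /min)
    intermediate C ⇌ target (K = 2.51, k = 0.0172 /min)
    capture agent + intermediate B → trapped intermediate (k = 0.554 /M/min)

The flasks give 65.8 % in blue, 58.8 % in amber and 69.7 % in teal, so teal stands highest. At the asked time, trapped intermediate is 1.99 % in teal against 6.89 % in blue. Amber holds 9.17 % as substrate, intermediate A and intermediate B, against the 8.07 % the drain time gave.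

Left until 25 h, amber should keep 0.231 % unfinished, which puts target near 67.2 %. That flask gives 66.1 %, with 0.501 % in those three forms.

The runs are simulated on assumed constants; the scatter is artificial.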